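**Remark on the chemistry:** locants C1–C6 refer to ring A of the target (C1 hydroxyl, C2 aryloxy), primed locants to ring B. Ketene acetal 7 is carried into step 5 without chromatography; the configurations of the transient adducts 8 and 9 are erased on aromatization.

## The problem

The target 12, 3,4,6-tribromo-2-(2,4-dibromophenoxy)phenol, is a diaryl ether of two bromoarene rings. Ring A carries the hydroxyl at C1, the aryloxy group at C2, bromine at C3, C4 and C6 and its only hydrogen at C5; ring B is a 2,4-dibromophenyl group. The molecule is flat and has no stereocenter, so the problem is purely regiochemical: seven heteroatom substituents must each reach the right carbon. The ether oxygen has three ortho substituents (OH and Br on ring A, Br on ring B), and a late C–O coupling would have to choose among several C–Br bonds, so the ether link is a poor place for a late bond. The five aryl C–Br bonds will not survive alkyllithiums, low-valent transition metals or strong amide bases (the C3'–H between the ring-B bromines is open to ortho-metalation and halogen migration), and the free phenol is easily over-brominated or oxidized. The C3 bromine is meta to the hydroxyl, so hydroxyl-directed substitution cannot place it and it is best brought in with the ring carbons. The enabling feature is that the oxygen-bearing carbons C1 and C2 are neighbours flanked by the brominated carbons C6 and C3, with C4–C5 closing the ring. C1–C2 is therefore a masked ketene acetal of (2,4-dibromophenoxy)acetic acid, C3–C4–C5–C6 is the carbon diene of 2,5-dibromothiophene 1,1-dioxide 2, and the C4 bromine, para to the hydroxyl, can be added last.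

## Retrosynthesis

**C4–Br.** The bromine at C4 of 12 is cut to give 3,6-dibromo-2-(2,4-dibromophenoxy)phenol 11. This is the C–Br bond to cut because it lies para to the hydroxyl with both ortho positions occupied, so the forward bromination has one strongly preferred site. The C3 bromine is meta to the hydroxyl, and the remaining bromines can arrive inside the building blocks 1 and 3. Removing C4–Br also makes the C3–C6 fragment symmetric, which allows a symmetric diene in the next cut. The forward step must stop at one bromine and leave C5 and ring B alone.

**Ring A.** In 11 the bonds C2–C3 and C1–C6 are cut together, back through aryl silyl ether 10, cyclohexadiene ketal 9 and bicyclic sulfone 8 to 2,5-dibromothiophene 1,1-dioxide 2 and the bis(trimethylsilyl) ketene acetal 7. The neighbouring cut, the C2–O ether bond, would mean coupling at an oxygen with three ortho substituents in the presence of competing C–Br bonds. The two-bond cut instead turns the hindered diaryl ether into an ordinary alkyl aryl ether that is already present in 7. A pentasubstituted benzene becomes a four-carbon and a two-carbon piece, each a few steps from commodity chemicals, and the symmetry of 2 removes any question of orientation. The forward reaction asks three things: the electron-poor diene and the electron-rich alkene must combine faster than 2 dimerizes, the sulfonyl bridge must leave, and aromatization must expel a silyloxy group and not the phenoxide of 3. The last point is built in, since C1 holds two oxygen leaving groups and no hydrogen while C2 holds the only removable hydrogen.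

**The ketene acetal.** Both O–Si bonds of 7 are cut, back through silyl ester 6 to (2,4-dibromophenoxy)acetic acid 5, and the O–CH2 bond of 5 is cut to 2,4-dibromophenol 3 and bromoacetic acid 4. Passing through silyl ester 6 and not through the dianion of 5 leaves a single acidic C–H. One equivalent of a silylamide base at low temperature then suffices, and that base is too weak to metalate ring B between its bromines. Ring B and its two bromines are bought in 3 and never touched again. The forward steps are a Williamson etherification, a carboxylate silylation and an enolate O-silylation.

**The diene.** The two S–O bonds of 2 are cut to 2,5-dibromothiophene 1. This beats building the brominated sulfone ring from acyclic material, because 1 is a commodity chemical with both bromines already on the right carbons. The forward oxidation must overcome the low nucleophilicity of a dibrominated thiophene sulfur, which calls for a strongly electrophilic peracid, and the dioxide must be handled so that it does not dimerize.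

## Roads not taken

**Alternative 1:** aryne aryloxybromination.
- **Cut:** the ether bond O–C1' and the neighbouring C2'–Br bond of ring B are disconnected together. Ring B comes from an unsubstituted aryne (released by fluoride from an ortho-silylaryl triflate) and ring A from 2-bromo-6-methoxyphenol A1.
- **Forward key step:** the phenoxide of A1 would add to the aryne, and the ortho-aryloxyaryl anion would abstract bromine from a perbrominated carbon donor. This gives 1-bromo-2-(2-bromophenoxy)-3-methoxybenzene A2, with no ring closed.
- **Merits:** the crowded ether bond forms without a transition metal and so without risk to C–Br bonds. The C2' bromine is placed by the mechanism. The route is short: A1 is purchasable and only demethylation and bromination follow, perhaps four steps against six here.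
- **Weak points:** the aryl anion can be protonated instead of brominated. Above all, three of the five bromines (C4, C6, C4') would still have to be introduced afterwards by electrophilic substitution on two rings. C4 and C6 lie para and ortho to the liberated hydroxyl and are easy. C4' lies on the less activated ring B, and the conditions needed there invite attack at C6' and C5. Carrying the C4' bromine on the aryne instead would make the aryne unsymmetrical and the addition unselective.
- **Comparison:** in step count this road is better than the chosen plan. The chosen plan sets against it that four of the five bromines arrive in fixed positions inside 1 and 3, that ring B is never brominated, and that the single late bromination has one strongly preferred site.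

**Alternative 2:** Claisen closure of a saturated ring A.
- **Cut:** the C1–C2 bond of a cyclohexane-1,3-dione that stands in for ring A.
- **Forward key step:** an alkoxide base would convert methyl 6-(2,4-dibromophenoxy)-5-oxohexanoate A3 into the ketone enolate at its aryloxy-bearing methylene, which attacks the ester and closes 2-(2,4-dibromophenoxy)cyclohexane-1,3-dione A4. One carbonyl of A4 would then become a vinyl bromide (3-bromo-2-(2,4-dibromophenoxy)cyclohex-2-en-1-one A5), the ring would be dehydrogenated to 3-bromo-2-(2,4-dibromophenoxy)phenol A6, and A6 would be brominated ortho and para to the hydroxyl to reach 12.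
- **Merits:** every step is textbook carbonyl chemistry. The closure is driven by the acidity of the 1,3-dione and has no competitor, since the other enolates could only close four-membered rings. A4 is symmetric, so either carbonyl may become C3–Br. The final bromination fills both remaining activated positions and needs no restraint.
- **Weak points:** ring A is made at the wrong oxidation level and without any bromine, so three adjustments follow the closure, and with two or three steps to A3 the sequence runs to about eight steps. The aromatization of A5 must oxidize C6 next to the carbonyl in preference to the allylic C4, beside a vinyl bromide and an enol ether.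
- **Comparison:** step for step this road is the more certain one, which the chosen plan cannot claim for its key step. The chosen plan offers in return about two steps fewer and a ring A that is aromatic on arrival, with both oxygens and the C3 and C6 bromines in place.

**Alternative 3:** pyrone Diels–Alder for ring B.
- **Cut:** ring B at C1'–C2' and C5'–C6'.
- **Forward key step:** 3,5-dibromo-2H-pyran-2-one A7 would react as the diene with the aryl ethynyl ether 1-bromo-2-(ethynyloxy)-3-methoxybenzene A8, derived from A1, and the bridged lactone would decarboxylate to 1-bromo-2-(2,4-dibromophenoxy)-3-methoxybenzene A9. Demethylation to A6 and twofold bromination would finish.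
- **Merits:** it mirrors the chosen logic, with ring B and both its bromines assembled in one cycloaddition–extrusion. An alkyne dienophile gives the arene directly, so no elimination has to choose a leaving group. The polarity of the partners (nucleophilic terminal alkyne carbon to C6 of A7, oxygen-bearing carbon to C3) points to the required 2',4' pattern.
- **Weak points:** the ring-forming step is spent on the ring that can be bought, since 3 is a commodity phenol, while ring A still needs demethylation and two brominations. A8 is hard to reach, because the usual route to ethynyl ethers treats a dichlorovinyl ether with an alkyllithium, and the ring-A bromide would undergo halogen–metal exchange. With an unsymmetrical diene and an unsymmetrical alkyne the orientation must be trusted, not guaranteed.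
- **Comparison:** the length is about the same, and in the aromatization event this road is cleaner. The chosen plan answers with a symmetric diene that makes orientation a non-issue, a dienophile made without any organolithium, and ring construction aimed at ring A, the ring whose pattern cannot be bought.

Key step: step 5

## Route

Step 1
Reactants: 1 2,5-dibromothiophene
Product: 2 2,5-dibromothiophene 1,1-dioxide
Conditions: H2O2 (50% aq.), (CF3CO)2O, MeCN–CH2Cl2, 0 °C → rt
Reagents that add atoms: trifluoroperacetic acid, OOC(=O)C(F)(F)F (made in the flask from hydrogen peroxide, OO, and trifluoroacetic anhydride, O=C(OC(=O)C(F)(F)F)C(F)(F)F)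
Why: Peracid oxidation of a thiophene at sulfur to the 1,1-dioxide; the dibrominated ring is too electron-poor for ordinary peracids but should yield to trifluoroperacetic acid, the sulfoxide stage being oxidized faster than the thiophene, and the two alpha bromines slow the [4+2] self-dimerization so that the dioxide should be isolable.

Step 2
Reactants: 3 2,4-dibromophenol; 4 bromoacetic acid
Product: 5 (2,4-dibromophenoxy)acetic acid
Conditions: NaOH, H2O, reflux; then HCl
Reagents that add atoms: none
Why: Williamson ether synthesis: the phenoxide displaces bromide from bromoacetate in aqueous alkali and acidification should precipitate the aryloxyacetic acid; the aryl bromides are inert to these conditions.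

Step 3
Reactants: 5 (2,4-dibromophenoxy)acetic acid
Product: 6 trimethylsilyl (2,4-dibromophenoxy)acetate
Conditions: Me3SiCl, Et3N, THF, 0 °C → rt
Reagents that add atoms: chlorotrimethylsilane, C[Si](C)(C)Cl
Why: Silyl ester formation from a carboxylic acid with a chlorosilane and an amine base; it removes the acidic O–H so that step 4 needs only one equivalent of base and delivers an acetal with two identical silyloxy groups.

Step 4
Reactants: 6 trimethylsilyl (2,4-dibromophenoxy)acetate
Product: 7 2-(2,4-dibromophenoxy)-1,1-bis(trimethylsilyloxy)ethene
Conditions: Me3SiCl, LiN(SiMe3)2, THF, –78 °C → rt
Reagents that add atoms: chlorotrimethylsilane, C[Si](C)(C)Cl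
Why: Enolate O-silylation of a silyl ester to a bis(silyl) ketene acetal (Ainsworth-type): LiN(SiMe3)2 removes the one acidic C–H of 6 at –78 °C and the chlorosilane already present traps the enolate on oxygen before it can condense; the silylamide is too weak a base to metalate C3'–H between the ring-B bromines, which LiN(iPr)2 or a dianion protocol would risk.

Step 5
Reactants: 2 2,5-dibromothiophene 1,1-dioxide; 7 2-(2,4-dibromophenoxy)-1,1-bis(trimethylsilyloxy)ethene
Product: 11 3,6-dibromo-2-(2,4-dibromophenoxy)phenol, via bicyclic sulfone adduct 8 (not isolated), via cyclohexadiene bis-silyl ketal 9 (not isolated), via aryl trimethylsilyl ether 10 (not isolated)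
Conditions: PhMe, 25 → 90 °C, Ar stream; then 1 M HCl, THF, rt
Reagents that add atoms: none
Why: Inverse-electron-demand Diels–Alder reaction followed by cheletropic extrusion and elimination, the known behaviour of halogenated thiophene 1,1-dioxides toward enol ethers and enamines and the sulfur counterpart of the ketene-acetal benzannulation of 2-pyrones. The low-lying LUMO of sulfonyl diene 2 and the high HOMO of ketene acetal 7 should join the aryloxy-bearing carbon and the acetal carbon to the two C–Br termini, concertedly or through a zwitterion (silyloxy-stabilized carbenium ion, sulfonyl-stabilized allyl anion) that collapses to the same adduct 8. Ring A is thus closed as a six-membered carbocycle by an intermolecular [4+2] union of a four-carbon and a two-carbon piece (bonds C2–C3 and C1–C6), and the strained 7-thiabicyclo[2.2.1]heptene dioxide 8 should lose SO2 cheletropically to give cyclohexadiene 9. Ionization of one silyloxy group at C1 gives a silyloxy-stabilized pentadienyl cation that loses the C2 proton to form aryl silyl ether 10, and dilute acid cleaves the O–Si bond to phenol 11; any 9 that reaches the work-up is hydrolysed at the ketal carbon and enolizes to the same phenol. No stereocenter survives: the configurations at C2 and at the bridgeheads of 8 and 9 are uncontrolled and are erased on aromatization. The selectivity needed is loss of silanol and not of the phenoxide of 3, which is secured because C1 holds two oxygen leaving groups and no hydrogen while C2 holds the only removable hydrogen and C3 is already sp2; orientation is no issue because diene 2 is symmetric. Excess 7 and removal of SO2 in the argon stream should keep dimerization of 2 and attack of SO2 on 7 in check.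

Step 6
Reactants: 11 3,6-dibromo-2-(2,4-dibromophenoxy)phenol
Product: 12 3,4,6-tribromo-2-(2,4-dibromophenoxy)phenol
Conditions: Br2 (1.0 equiv), AcOH, rt
Reagents that add atoms: bromine, BrBr
Why: Electrophilic aromatic bromination: both positions ortho to the hydroxyl are occupied, so the hydroxyl directs to C4 alone, whereas C5 is para only to the weakly donating diaryl-ether oxygen and ring B is deactivated by two bromines; one equivalent should stop the reaction at the target.

## Compound list

1 | 2,5-dibromothiophene | Brc1ccc(Br)s1 | starting material
2 | 2,5-dibromothiophene 1,1-dioxide | O=S1(=O)C(Br)=CC=C1Br | intermediate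
3 | 2,4-dibromophenol | Oc1ccc(Br)cc1Br | starting material
4 | bromoacetic acid | OC(=O)CBr | starting material
5 | (2,4-dibromophenoxy)acetic acid | OC(=O)COc1ccc(Br)cc1Br | intermediate
6 | trimethylsilyl (2,4-dibromophenoxy)acetate | C[Si](C)(C)OC(=O)COc1ccc(Br)cc1Br | intermediate
7 | 2-(2,4-dibromophenoxy)-1,1-bis(trimethylsilyloxy)ethene | C[Si](C)(C)OC(O[Si](C)(C)C)=COc1ccc(Br)cc1Br | intermediate
8 | 1,4-dibromo-5-(2,4-dibromophenoxy)-6,6-bis(trimethylsilyloxy)-7-thiabicyclo[2.2.1]hept-2-ene 7,7-dioxide (racemic, endo/exo unassigned) | O=S1(=O)C2(Br)C=CC1(Br)C(O[Si](C)(C)C)(O[Si](C)(C)C)C2Oc1ccc(Br)cc1Br | intermediate (not isolated)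
9 | 1,4-dibromo-6-(2,4-dibromophenoxy)-5,5-bis(trimethylsilyloxy)cyclohexa-1,3-diene (racemic) | BrC1=CC=C(Br)C(O[Si](C)(C)C)(O[Si](C)(C)C)C1Oc1ccc(Br)cc1Br | intermediate (not isolated)
10 | [3,6-dibromo-2-(2,4-dibromophenoxy)phenoxy]trimethylsilane | C[Si](C)(C)Oc1c(Br)ccc(Br)c1Oc1ccc(Br)cc1Br | intermediate (not isolated)
11 | 3,6-dibromo-2-(2,4-dibromophenoxy)phenol | Oc1c(Br)ccc(Br)c1Oc1ccc(Br)cc1Br | intermediate
12 | 3,4,6-tribromo-2-(2,4-dibromophenoxy)phenol | Oc1c(Br)cc(Br)c(Br)c1Oc1ccc(Br)cc1Br | target

## Step count and least certain steps

Total steps: 6. Longest linear sequence: 5 steps (3 + 4 → 5 → 6 → 7 → 11 → 12); the diene branch adds one step (1 → 2) before the convergence in step 5.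

**Step 5 (key step).**
- **Risk:** the two bond-forming centres on each side are fully substituted, so the cycloaddition may be slow enough for self-dimerization of the diene and protodesilylation of the acetal to take over. The acetal may also add in a stepwise conjugate sense, and the zwitterion may expel bromide with silyl transfer or close to a four-membered ring instead of the bicycle.
- **Fallback:** ring A is bought and the ether bond is made by nucleophilic aromatic substitution. Setting out from 3, its potassium phenoxide (K2CO3, DMF, 100 °C) displaces fluoride from the catalogue building block 3,6-dibromo-2-fluorobenzaldehyde F1, activated by the ortho formyl group, to give 3,6-dibromo-2-(2,4-dibromophenoxy)benzaldehyde F2. Baeyer–Villiger oxidation with mCPBA (CH2Cl2, rt) moves the aryl group to oxygen and gives 3,6-dibromo-2-(2,4-dibromophenoxy)phenyl formate F3. Cleavage of the formate with KOH in aqueous MeOH and acidification returns to the route at 11.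

**Step 4.**
- **Risk:** C-silylation or Claisen self-condensation of the enolate, cleavage of the O–Si ester bond by the amide, and hydrolysis of the very moisture-sensitive bis(silyl) acetal during isolation.
- **Fallback:** one oxygen is carried as a methyl ether and no amide base is used. Setting out from 5, Fischer esterification (MeOH, cat. H2SO4, reflux) gives methyl (2,4-dibromophenoxy)acetate F4, and soft enolization (Me3SiOTf, Et3N, Et2O, 0 °C) gives 2-(2,4-dibromophenoxy)-1-methoxy-1-(trimethylsilyloxy)ethene F5. F5 is heated with 2 as in step 5. The bicyclic adduct F6 loses SO2 to give the mixed methyl silyl ketal F7, which aromatizes by loss of silanol to 1,4-dibromo-2-(2,4-dibromophenoxy)-3-methoxybenzene F8 or by loss of methanol to 10. Acid work-up and then BBr3 (CH2Cl2, –78 °C → rt), which cleaves the methyl ether of F8 but not the diaryl ether, converge both products and return to the route at 11.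

**Step 1.**
- **Risk:** slow oxidation of the deactivated sulfur, while the dioxide once formed may dimerize by [4+2] addition with loss of SO2 or be degraded by excess peracid.
- **Fallback:** the oxidation is run on an electron-rich, sterically shielded thiophene and the bromines are restored afterwards. Setting out from 1, double bromine–lithium exchange (n-BuLi, THF, –78 °C) gives thiophene-2,5-diyldilithium F9, which is silylated with Me3SiCl to 2,5-bis(trimethylsilyl)thiophene F10. mCPBA (CH2Cl2, rt) oxidizes F10 to 2,5-bis(trimethylsilyl)thiophene 1,1-dioxide F11. Twofold ipso-bromodesilylation (Br2, AgBF4, CH2Cl2) returns to the route at 2.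

**Step 6.**
- **Risk:** competing substitution at C5, para to the ether oxygen, or a second bromination (including ipso attack) where bromine is in local excess.
- **Fallback:** the C4 substituent is introduced as nitrogen by an electrophile that attacks only para to a free phenol, and is then exchanged for bromine. Setting out from 11, nitrosation (NaNO2, aq. AcOH–H2SO4, 0 °C) gives 3,6-dibromo-2-(2,4-dibromophenoxy)-4-nitrosophenol F12. Reduction with Na2S2O4 (aq. EtOH) gives 4-amino-3,6-dibromo-2-(2,4-dibromophenoxy)phenol F13. Diazotization (NaNO2, HBr, 0 °C) gives 2,5-dibromo-3-(2,4-dibromophenoxy)-4-hydroxybenzenediazonium bromide F14, and a Sandmeyer reaction (CuBr, HBr, 60 °C) returns to the route at the target 12.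

## Further compounds

F1 | step 5 | 3,6-dibromo-2-fluorobenzaldehyde | O=Cc1c(F)c(Br)ccc1Br
F2 | step 5 | 3,6-dibromo-2-(2,4-dibromophenoxy)benzaldehyde | O=Cc1c(Br)ccc(Br)c1Oc1ccc(Br)cc1Br
F3 | step 5 | 3,6-dibromo-2-(2,4-dibromophenoxy)phenyl formate | O=COc1c(Br)ccc(Br)c1Oc1ccc(Br)cc1Br
F4 | step 4 | methyl (2,4-dibromophenoxy)acetate | COC(=O)COc1ccc(Br)cc1Br
F5 | step 4 | 2-(2,4-dibromophenoxy)-1-methoxy-1-(trimethylsilyloxy)ethene (E/Z mixture) | COC(O[Si](C)(C)C)=COc1ccc(Br)cc1Br
F6 | step 4 | 1,4-dibromo-5-(2,4-dibromophenoxy)-6-methoxy-6-(trimethylsilyloxy)-7-thiabicyclo[2.2.1]hept-2-ene 7,7-dioxide (racemic, mixture of diastereomers) | COC1(O[Si](C)(C)C)C(Oc2ccc(Br)cc2Br)C2(Br)C=CC1(Br)S2(=O)=O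
F7 | step 4 | 1,4-dibromo-6-(2,4-dibromophenoxy)-5-methoxy-5-(trimethylsilyloxy)cyclohexa-1,3-diene (racemic, mixture of diastereomers) | COC1(O[Si](C)(C)C)C(Br)=CC=C(Br)C1Oc1ccc(Br)cc1Br
F8 | step 4 | 1,4-dibromo-2-(2,4-dibromophenoxy)-3-methoxybenzene | COc1c(Br)ccc(Br)c1Oc1ccc(Br)cc1Br
F9 | step 1 | thiophene-2,5-diyldilithium | [Li]c1ccc([Li])s1
F10 | step 1 | 2,5-bis(trimethylsilyl)thiophene | C[Si](C)(C)c1ccc([Si](C)(C)C)s1
F11 | step 1 | 2,5-bis(trimethylsilyl)thiophene 1,1-dioxide | C[Si](C)(C)C1=CC=C([Si](C)(C)C)S1(=O)=O
F12 | step 6 | 3,6-dibromo-2-(2,4-dibromophenoxy)-4-nitrosophenol | Oc1c(Br)cc(N=O)c(Br)c1Oc1ccc(Br)cc1Br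
F13 | step 6 | 4-amino-3,6-dibromo-2-(2,4-dibromophenoxy)phenol | Nc1cc(Br)c(O)c(Oc2ccc(Br)cc2Br)c1Br
F14 | step 6 | 2,5-dibromo-3-(2,4-dibromophenoxy)-4-hydroxybenzenediazonium bromide | [Br-].N#[N+]c1cc(Br)c(O)c(Oc2ccc(Br)cc2Br)c1Br
A1 | alternative 1 | 2-bromo-6-methoxyphenol | COc1cccc(Br)c1O
A2 | alternative 1 | 1-bromo-2-(2-bromophenoxy)-3-methoxybenzene | COc1cccc(Br)c1Oc1ccccc1Br
A3 | alternative 2 | methyl 6-(2,4-dibromophenoxy)-5-oxohexanoate | COC(=O)CCCC(=O)COc1ccc(Br)cc1Br
A4 | alternative 2 | 2-(2,4-dibromophenoxy)cyclohexane-1,3-dione | O=C1CCCC(=O)C1Oc1ccc(Br)cc1Br
A5 | alternative 2 | 3-bromo-2-(2,4-dibromophenoxy)cyclohex-2-en-1-one | O=C1CCCC(Br)=C1Oc1ccc(Br)cc1Br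
A6 | alternative 2 | 3-bromo-2-(2,4-dibromophenoxy)phenol | Oc1cccc(Br)c1Oc1ccc(Br)cc1Br
A7 | alternative 3 | 3,5-dibromo-2H-pyran-2-one | O=C1OC=C(Br)C=C1Br
A8 | alternative 3 | 1-bromo-2-(ethynyloxy)-3-methoxybenzene | COc1cccc(Br)c1OC#C
A9 | alternative 3 | 1-bromo-2-(2,4-dibromophenoxy)-3-methoxybenzene | COc1cccc(Br)c1Oc1ccc(Br)cc1Br
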